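## Structural features

The target is a 2,3-dihydro-1-benzofuran (benzene ring A fused to dihydrofuran ring B) whose ring A is fully substituted. It carries a hydroxyl group on C4, an acetyl group on C5, a hydroxyl group on C6, and on C7 a CH2 group bonded to C3 of a 6-ethyl-4-hydroxy-5-methylpyran-2-one (ring C). C2 of ring B bears a 6-methylhepta-1,5-dien-2-yl chain and is the only stereocentre (R). It has no stereogenic neighbour, but it is allylic and bonded to the aryl ether oxygen O1, so the C2–O1 bond can ionize under Lewis acids, strong Brønsted acids or zerovalent palladium. The 1,1-disubstituted and trisubstituted double bonds exclude hydrogenation and cationic conditions, the acylphloroglucinol core is easily oxidized, and the CH2 bridge between two enol-type rings can be cleaved in a retro-Mannich sense on prolonged heating with acid or base. The real difficulty is regiochemical: C5 and C7 of the 4,6-dioxygenated bicycle each lie between two oxygen-bearing carbons and respond alike to electrophiles, yet acetyl must go to C5 and the bridge to C7. The key step exploits the fact that on ring A the acetyl carbon C5 and the hydroxyl carbon C6 are adjacent and that C5 has the C4 oxygen on its other side. That triad is exactly what forms when a carboxylic acid adds across a C5–C6 aryne polarized by a C4 alkoxy group. With C5 filled in this way, C7 is the only open carbon of ring A and the bridge can be attached without a choice.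

## Logic of the disconnections

23 is cut at both bonds of the bridging CH2 (C7–CH2 and CH2–C3 of ring C). The bridge joins two enol-type nucleophiles, so it is best introduced as a one-carbon electrophile that converts 20 through 21 into the acceptor 22. This divides the target into 15, which holds ring A, ring B and the stereocentre, and the achiral 20. The forward step must alkylate carbon and not oxygen, must run without strong acid, and depends on C7 being the only unsubstituted carbon of ring A in 15.

20 is cut at the C4–C5 bond and at the lactone O1–C2 bond of ring C. This leads through 19 to 17 and 18, and 17 comes from 16 by O-silylation. The cut follows the polarity of a ketone enol and a 1,3-diacyl dication equivalent. Because 16 is symmetrical there is no regiochemistry to control. The forward step must acylate carbon first and oxygen second.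

15 is traced to 14 by cutting the O–CH2 bond of the acetal on the C4 oxygen. That oxygen has to be an ether while the aryne is generated, because a free phenoxide would spoil the polarization. An acetal is chosen because, placed ortho to the new acetyl group, it leaves under acid mild enough to spare the C2–O1 bond and the two alkenes.

14 is cut at the C5–C(acyl) bond and the C6–O bond, giving 10 and 11 by way of 12 and 13. This is the only cut that installs acetyl and hydroxyl together and in a fixed mutual order, and it needs no Lewis acid. The forward step demands that oxygen adds at C6 and carbon at C5, which the C4 ether secures, and that the acyl shift in 13 is faster than its protonation.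

10 is cut at the S–O bond to give 9, and 9 at the carbamate C–O bond to give 8. The carbamate is needed as a directing group and the sulfonate as a leaving group on the same oxygen, so one is exchanged for the other. The forward steps must not be acidic, because the aryl–silicon bond of this electron-rich ring is acid-labile.

8 is cut at the C5–Si bond to give 6 by way of 7. C5 lies between two chelating oxygen substituents, so deprotonation there is favoured over C7, which has only one. The forward step must trap 7 with silicon before the carbamoyl group can migrate.

6 is cut at the acetal O–C bond to give 5, and 5 at C3a–C3 and O1–C2 to give 3 and 4. The second cut removes ring B, the side chain and the stereocentre in one operation and reaches a C2-symmetric aryl iodide and a commercial diene. The forward step must add the aryl group to the terminal carbon of the monosubstituted double bond of 4 and close the C–O bond with control of configuration.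

3 is cut at the C–I bond to give 2, and 2 at the carbamate O–C bond to give 1. Placing the carbamate on the triol while its three oxygens are still equivalent marks the future C6 oxygen by symmetry. No later step then has to choose between the C4 and C6 hydroxyl groups. The forward steps need only control of the degree of substitution and iodination between the two free hydroxyl groups.

## Other disconnections considered

Alternative 1: The cut goes through both bonds that ring B makes to ring A, C3a–C3 and C7a–O1, at a late stage.
- Forward key step: the fully substituted aryl iodide A2 and the enantiopure terminal epoxide A3 would be joined under palladium catalysis with norbornene A4 as transient mediator. The aryl–norbornyl palladacycle would open the epoxide at its CH2 group (C3a–C3), A4 would be extruded, and the alkoxide would close onto the former C–I carbon (C7a–O1) to give A1.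
- In its favour: the stereocentre comes from A3 and is not touched, so its configuration is fixed by a reagent and not by a catalyst. On this point the alternative is the better plan. It is also more convergent, and the ortho substituent that the relay needs next to iodine is supplied by the bridge.
- Against it: A2 is an electron-rich iodide whose single C–H bond sits beside an acetal oxygen on an otherwise full ring, and it carries an enolizable ketone and a pyranone that can bind palladium. The epoxide carbon of A3 is next to a fully substituted carbinol carbon, which should slow ring opening. The diene is only masked in A1, so a Peterson elimination and removal of three acetal groups would follow.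
- Comparison: structurally, A2 requires the same two decisions on ring A (acetyl at C5, bridge at C7) that the chosen plan settles with the aryne, so nothing is gained there. Mechanistically the relay has more stages that can stall than fluoride-triggered aryne formation. In step count the plans are about equal up to the key step, and the alternative is longer after it.

Alternative 2: The cut isolates C2 as one inserted carbon between C3 and C1' of the side chain.
- Forward key step: the benzylboronic ester A6, (dichloromethyl)lithium A7 and the alkenylmagnesium bromide A8 would be combined in one flask. The benzyl group would shift from boron to carbon with loss of chloride, then the alkenyl group would do the same with inversion at carbon, giving A5. Its C–B bond would later be oxidized with retention, and the alkoxide would close ring B by displacing an ortho fluoride.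
- In its favour: the chiral diol on boron governs both shifts. This reagent control is at least the equal of the ligand control in step 3 of the chosen plan and is the more predictable. No transition metal is required.
- Against it: A5 is an α-substituted allylboronic ester, open to 1,3-boron shift before oxidation. After ring closure two further fluorides would have to be exchanged for oxygen on a ring that loses electrophilicity with each exchange. The placement of acetyl at C5 and of the bridge at C7 is left unsolved.
- Comparison: the alternative is stronger on the stereocentre and weaker on ring A, which is where the difficulty lies. It would still need a C5-selective acylation of the kind the aryne supplies, and it would be several steps longer.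

Alternative 3: The cut is the C3–C4 bond of ring C, so the pyranone is assembled on the finished dihydrobenzofuran.
- Forward key step: the enol ester A10 would be treated with base. The enolate of the CH2 group next to the bridge would attack the methyl ester held cis across the enol double bond, and loss of methoxide would give A9.
- In its favour: the bridge carbon is attached to C7 by ordinary C–C bond formation, which avoids the methide 22 and its self-condensation. On that point the alternative is the better plan. The stereocentre would be set as in the chosen route, so the two are equal there.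
- Against it: the acetyl CH3 on C5 is more acidic than the ester CH2 and would be deprotonated first. Its enolate and the released methoxide can attack the enol ester, which is an activated acyl donor. The closure needs the Z enol ester. Building the three-carbon ester arm on C7 would take a formylation, an olefination and a conjugate reduction that spares two other double bonds.
- Comparison: mechanistically the Claisen closure competes with intramolecular acyl transfers that the chosen one-step coupling does not face. In step count it adds at least four operations after the point where the chosen plan needs one.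

Key step: step 8

Remarks on the chemistry:
- Compounds 10 and 14 and the key-step products of the three alternatives were checked for constitution and for the 2R configuration against 23. No correction is needed.
- The route keeps the structure of 10 but changes how its oxygens are differentiated. The carbamate is placed on 1 before iodination, so the C4 and C6 oxygens are distinguished by symmetry and not by a selective reaction on a diol. An N,N-diethyl carbamate is used because it survives the basic palladium step.
- Assumption: the antipode of the chiral phosphine that gives 2R in step 3 is fixed by a test reaction, both antipodes being available.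
- Assumption: 1 is used in anhydrous form, and the double-bond geometry of 17 has no bearing on step 11.

## Route

Step 1
Reactants: 1 benzene-1,3,5-triol (phloroglucinol)
Product: 2 3,5-dihydroxyphenyl N,N-diethylcarbamate
Conditions: 1 (3 equiv), Et2NCOCl (1 equiv), K2CO3 (1.1 equiv), acetone, reflux; excess 1 removed with water
Reagents that add atoms: N,N-diethylcarbamoyl chloride, CCN(CC)C(Cl)=O
Why: O-carbamoylation of a phenoxide by a carbamoyl chloride; the three hydroxyl groups of 1 are equivalent, so only the degree of substitution needs control, which the excess of water-soluble 1 provides.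

Step 2
Reactants: 2 3,5-dihydroxyphenyl N,N-diethylcarbamate
Product: 3 3,5-dihydroxy-4-iodophenyl N,N-diethylcarbamate
Conditions: I2 (1.0 equiv), NaHCO3 (1.1 equiv), THF–H2O, 0 °C
Reagents that add atoms: iodine, II
Why: Electrophilic aromatic iodination of a resorcinol monoanion in aqueous NaHCO3, which in resorcinol itself goes to the carbon between the two hydroxyl groups; here that carbon is also the only one not next to the bulky carbamate, and the C2-symmetric product should show one aromatic proton signal where the unsymmetrical isomer would show two.

Step 3
Reactants: 3 3,5-dihydroxy-4-iodophenyl N,N-diethylcarbamate; 4 myrcene (7-methyl-3-methylideneocta-1,6-diene)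
Product: 5 (2R)-4-hydroxy-2-(6-methylhepta-1,5-dien-2-yl)-2,3-dihydro-1-benzofuran-6-yl N,N-diethylcarbamate
Conditions: 4 (3 equiv), Pd(OAc)2 (5 mol %), chiral sulfinamide–monophosphine ligand (TY-Phos type, 12 mol %), PhONa (2.2 equiv), CH2Cl2, 80 °C, sealed tube
Reagents that add atoms: none
Why: Enantioselective Larock-type heteroannulation of a 1,3-diene (Heck insertion followed by Tsuji–Trost closure): oxidative addition of the C–I bond to zerovalent palladium, syn-carbopalladation of the monosubstituted double bond of 4 at its terminal carbon, and attack of the phenoxide on the internal terminus of the π-allylpalladium intermediate close the five-membered ring. C2 is set in this C–O bond formation under control of the chiral ligand, whose antipode is chosen for 2R. The two hydroxyl groups beside iodine are equivalent, so the closure has no regiochemical choice.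

Step 4
Reactants: 5 (2R)-4-hydroxy-2-(6-methylhepta-1,5-dien-2-yl)-2,3-dihydro-1-benzofuran-6-yl N,N-diethylcarbamate
Product: 6 (2R)-4-(methoxymethoxy)-2-(6-methylhepta-1,5-dien-2-yl)-2,3-dihydro-1-benzofuran-6-yl N,N-diethylcarbamate
Conditions: MOMCl (1.5 equiv), K2CO3 (2 equiv), acetone, 0 °C to rt
Reagents that add atoms: chloromethyl methyl ether, COCCl
Why: Williamson-type O-alkylation of the only free phenol; the acetal serves later both as a chelating group for lithiation at C5 and as the inductive group that polarizes the aryne.

Step 5
Reactants: 6 (2R)-4-(methoxymethoxy)-2-(6-methylhepta-1,5-dien-2-yl)-2,3-dihydro-1-benzofuran-6-yl N,N-diethylcarbamate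
Product: 8 (2R)-4-(methoxymethoxy)-2-(6-methylhepta-1,5-dien-2-yl)-5-(trimethylsilyl)-2,3-dihydro-1-benzofuran-6-yl N,N-diethylcarbamate, via C5 aryllithium 7 (not isolated)
Conditions: s-BuLi (1.2 equiv), TMEDA (1.2 equiv), THF, −78 °C; then Me3SiCl (1.5 equiv), −78 °C to rt
Reagents that add atoms: chlorotrimethylsilane, C[Si](C)(C)Cl
Why: Directed ortho-metalation: the carbamate carbonyl and the acetal oxygen both hold lithium over C5, the carbon between them, whereas C7 has the carbamate on one side and only the non-chelating ring oxygen on the other; trapping at −78 °C should outrun the anionic ortho-Fries shift.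

Step 6
Reactants: 8 (2R)-4-(methoxymethoxy)-2-(6-methylhepta-1,5-dien-2-yl)-5-(trimethylsilyl)-2,3-dihydro-1-benzofuran-6-yl N,N-diethylcarbamate
Product: 9 (2R)-4-(methoxymethoxy)-2-(6-methylhepta-1,5-dien-2-yl)-5-(trimethylsilyl)-2,3-dihydro-1-benzofuran-6-ol
Conditions: LiAlH4 (2 equiv), THF, 0 to 40 °C; then H2O, 15% aq. NaOH
Reagents that add atoms: none
Why: Hydride reduction of the carbamate carbonyl releases the phenoxide; isolated alkenes, the acetal and the aryl–silicon bond are inert to LiAlH4, and the basic work-up avoids protodesilylation.

Step 7
Reactants: 9 (2R)-4-(methoxymethoxy)-2-(6-methylhepta-1,5-dien-2-yl)-5-(trimethylsilyl)-2,3-dihydro-1-benzofuran-6-ol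
Product: 10 (2R)-4-(methoxymethoxy)-2-(6-methylhepta-1,5-dien-2-yl)-5-(trimethylsilyl)-2,3-dihydro-1-benzofuran-6-yl trifluoromethanesulfonate
Conditions: PhNTf2 (1.2 equiv), DBU (1.5 equiv), MeCN, rt to 40 °C
Reagents that add atoms: N-phenylbis(trifluoromethanesulfonimide), O=S(=O)(N(c1ccccc1)S(=O)(=O)C(F)(F)F)C(F)(F)F
Why: O-sulfonylation of an ortho-silyl phenoxide by a neutral triflyl donor under amine base; no acid is generated, so the aryl–silicon bond and the acetal persist.

Step 8
Reactants: 10 (2R)-4-(methoxymethoxy)-2-(6-methylhepta-1,5-dien-2-yl)-5-(trimethylsilyl)-2,3-dihydro-1-benzofuran-6-yl trifluoromethanesulfonate; 11 acetic acid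
Product: 14 1-[(2R)-6-hydroxy-4-(methoxymethoxy)-2-(6-methylhepta-1,5-dien-2-yl)-2,3-dihydro-1-benzofuran-5-yl]ethanone, via C5–C6 aryne 12 (not isolated), via C5 arylcesium acetate 13 (not isolated)
Conditions: 11 (1.2 equiv), CsF (4 equiv), THF (0.05 M), 125 °C, sealed tube
Reagents that add atoms: none
Why: CsF attacks silicon in 10, the aryl anion expels triflate, and the C5–C6 aryne 12 forms under neutral conditions free of Lewis acid. Acetate, made from 11 and CsF, adds through oxygen to C6 because the C4 methoxymethoxy group distorts the aryne, making C6 the more electrophilic carbon and placing the developing negative charge at C5 beside the inductively withdrawing oxygen; this is the regiocontrol the step needs. The aryl anion 13 then attacks the carbonyl group of its own neighbouring acetate through a four-membered transition structure, and collapse of that strained alkoxide gives the C5 ketone and the C6 phenoxide, which is protonated on work-up. The closest known reaction type is the fluoride-induced insertion of arynes into the C–O bond of carboxylic acids, which converts 3-alkoxyarynes into 2-acyl-3-alkoxyphenols. No ring is closed and no stereocentre is formed; C2 is remote and untouched. The second selectivity needed, acyl shift over protonation of 13, is favoured by keeping free acid scarce (near-stoichiometric 11, excess CsF) and by the high temperature. The result, acetyl on C5 with a free hydroxyl on C6 and C7 left open, is one that electrophilic acylation of the 4,6-dioxygenated ring could not guarantee.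

Step 9
Reactants: 14 1-[(2R)-6-hydroxy-4-(methoxymethoxy)-2-(6-methylhepta-1,5-dien-2-yl)-2,3-dihydro-1-benzofuran-5-yl]ethanone
Product: 15 1-[(2R)-4,6-dihydroxy-2-(6-methylhepta-1,5-dien-2-yl)-2,3-dihydro-1-benzofuran-5-yl]ethanone
Conditions: 2 M aq. HCl–MeOH (1:9), 40 °C
Reagents that add atoms: none
Why: Acid-catalysed methanolysis of an aryl methoxymethyl ether, which is fast when the ether is ortho to a carbonyl group; at this acidity the isolated alkenes should not be protonated, and O1, now a vinylogous ester oxygen para to the acetyl group, is too weakly basic for the C2–O1 bond to ionize.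

Step 10
Reactants: 16 pentan-3-one
Product: 17 trimethyl(pent-2-en-3-yloxy)silane
Conditions: Me3SiOTf (1.1 equiv), Et3N (1.3 equiv), CH2Cl2, 0 °C
Reagents that add atoms: trimethylsilyl trifluoromethanesulfonate, C[Si](C)(C)OS(=O)(=O)C(F)(F)F
Why: Soft enolization with O-silylation; the ketone is symmetrical, so only one constitutional enol ether can form, and its geometry is irrelevant.

Step 11
Reactants: 17 trimethyl(pent-2-en-3-yloxy)silane; 18 propanedioyl dichloride (malonyl dichloride)
Product: 20 6-ethyl-4-hydroxy-5-methyl-2H-pyran-2-one, via keto acid chloride 19 (not isolated)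
Conditions: 18 (1.0 equiv), Et2O, −78 °C to rt
Reagents that add atoms: none
Why: Pyranone synthesis from a silyl enol ether and malonyl dichloride: C-acylation with loss of Me3SiCl gives 19, whose enol oxygen then closes the six-membered lactone on the second acyl chloride with loss of HCl.

Step 12
Reactants: 15 1-[(2R)-4,6-dihydroxy-2-(6-methylhepta-1,5-dien-2-yl)-2,3-dihydro-1-benzofuran-5-yl]ethanone; 20 6-ethyl-4-hydroxy-5-methyl-2H-pyran-2-one
Product: 23 1-[(2R)-7-[(6-ethyl-4-hydroxy-5-methyl-2-oxo-2H-pyran-3-yl)methyl]-4,6-dihydroxy-2-(6-methylhepta-1,5-dien-2-yl)-2,3-dihydro-1-benzofuran-5-yl]ethanone, via Mannich base 21 (not isolated), via pyranone methide 22 (not isolated)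
Conditions: 20 (1.5 equiv), CH2=NMe2+ I− (1.4 equiv), MeCN, rt; then 15 (1.0 equiv), 70 °C
Reagents that add atoms: dimethylmethyleneammonium iodide, C=[N+](C)C.[I-]
Why: Mannich aminomethylation of the enolic C3 of 20 gives 21, thermal loss of dimethylamine gives the Michael acceptor 22, and conjugate addition of C7 of 15 followed by re-aromatization forms the bridge. C7 is the only unsubstituted carbon of ring A and is activated by the C6 hydroxyl group and O1. Keeping the iminium salt below the amount of 20 and letting it be consumed before 15 is added prevents aminomethylation of 15.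

## Compound list

1 | benzene-1,3,5-triol (phloroglucinol) | Oc1cc(O)cc(O)c1 | starting material
2 | 3,5-dihydroxyphenyl N,N-diethylcarbamate | CCN(CC)C(=O)Oc1cc(O)cc(O)c1 | intermediate
3 | 3,5-dihydroxy-4-iodophenyl N,N-diethylcarbamate | CCN(CC)C(=O)Oc1cc(O)c(I)c(O)c1 | intermediate
4 | myrcene (7-methyl-3-methylideneocta-1,6-diene) | C=CC(=C)CCC=C(C)C | starting material
5 | (2R)-4-hydroxy-2-(6-methylhepta-1,5-dien-2-yl)-2,3-dihydro-1-benzofuran-6-yl N,N-diethylcarbamate | C=C(CCC=C(C)C)[C@H]1Cc2c(O)cc(OC(=O)N(CC)CC)cc2O1 | intermediate
6 | (2R)-4-(methoxymethoxy)-2-(6-methylhepta-1,5-dien-2-yl)-2,3-dihydro-1-benzofuran-6-yl N,N-diethylcarbamate | C=C(CCC=C(C)C)[C@H]1Cc2c(OCOC)cc(OC(=O)N(CC)CC)cc2O1 | intermediate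
7 | [(2R)-6-(diethylcarbamoyloxy)-4-(methoxymethoxy)-2-(6-methylhepta-1,5-dien-2-yl)-2,3-dihydro-1-benzofuran-5-yl]lithium (formed in the flask) | C=C(CCC=C(C)C)[C@H]1Cc2c(OCOC)c([Li])c(OC(=O)N(CC)CC)cc2O1 | intermediate
8 | (2R)-4-(methoxymethoxy)-2-(6-methylhepta-1,5-dien-2-yl)-5-(trimethylsilyl)-2,3-dihydro-1-benzofuran-6-yl N,N-diethylcarbamate | C=C(CCC=C(C)C)[C@H]1Cc2c(OCOC)c([Si](C)(C)C)c(OC(=O)N(CC)CC)cc2O1 | intermediate
9 | (2R)-4-(methoxymethoxy)-2-(6-methylhepta-1,5-dien-2-yl)-5-(trimethylsilyl)-2,3-dihydro-1-benzofuran-6-ol | C=C(CCC=C(C)C)[C@H]1Cc2c(OCOC)c([Si](C)(C)C)c(O)cc2O1 | intermediate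
10 | (2R)-4-(methoxymethoxy)-2-(6-methylhepta-1,5-dien-2-yl)-5-(trimethylsilyl)-2,3-dihydro-1-benzofuran-6-yl trifluoromethanesulfonate | C=C(CCC=C(C)C)[C@H]1Cc2c(OCOC)c([Si](C)(C)C)c(OS(=O)(=O)C(F)(F)F)cc2O1 | intermediate
11 | acetic acid | CC(=O)O | starting material
12 | (2R)-5,6-didehydro-4-(methoxymethoxy)-2-(6-methylhepta-1,5-dien-2-yl)-2,3-dihydro-1-benzofuran, the C5–C6 aryne (formed in the flask) | C=C(CCC=C(C)C)[C@H]1CC2=C(OCOC)C#CC=C2O1 | intermediate
13 | [(2R)-6-(acetyloxy)-4-(methoxymethoxy)-2-(6-methylhepta-1,5-dien-2-yl)-2,3-dihydro-1-benzofuran-5-yl]cesium (formed in the flask) | C=C(CCC=C(C)C)[C@H]1Cc2c(OCOC)c([Cs])c(OC(C)=O)cc2O1 | intermediate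
14 | 1-[(2R)-6-hydroxy-4-(methoxymethoxy)-2-(6-methylhepta-1,5-dien-2-yl)-2,3-dihydro-1-benzofuran-5-yl]ethanone | C=C(CCC=C(C)C)[C@H]1Cc2c(OCOC)c(C(C)=O)c(O)cc2O1 | intermediate
15 | 1-[(2R)-4,6-dihydroxy-2-(6-methylhepta-1,5-dien-2-yl)-2,3-dihydro-1-benzofuran-5-yl]ethanone | C=C(CCC=C(C)C)[C@H]1Cc2c(O)c(C(C)=O)c(O)cc2O1 | intermediate
16 | pentan-3-one | CCC(=O)CC | starting material
17 | trimethyl(pent-2-en-3-yloxy)silane (mixture of double-bond isomers) | CC=C(CC)O[Si](C)(C)C | intermediate
18 | propanedioyl dichloride (malonyl dichloride) | O=C(Cl)CC(=O)Cl | starting material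
19 | 4-methyl-3,5-dioxoheptanoyl chloride (formed in the flask) | CCC(=O)C(C)C(=O)CC(=O)Cl | intermediate
20 | 6-ethyl-4-hydroxy-5-methyl-2H-pyran-2-one | CCc1oc(=O)cc(O)c1C | intermediate
21 | 3-[(dimethylamino)methyl]-6-ethyl-4-hydroxy-5-methyl-2H-pyran-2-one (formed in the flask) | CCc1oc(=O)c(CN(C)C)c(O)c1C | intermediate
22 | 6-ethyl-5-methyl-3-methylidene-2H-pyran-2,4(3H)-dione (formed in the flask) | CCC1=C(C)C(=O)C(=C)C(=O)O1 | intermediate
23 | 1-[(2R)-7-[(6-ethyl-4-hydroxy-5-methyl-2-oxo-2H-pyran-3-yl)methyl]-4,6-dihydroxy-2-(6-methylhepta-1,5-dien-2-yl)-2,3-dihydro-1-benzofuran-5-yl]ethanone | C=C(CCC=C(C)C)[C@H]1Cc2c(O)c(C(C)=O)c(O)c(Cc3c(O)c(C)c(CC)oc3=O)c2O1 | target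

## Step count and least certain steps

Total step count: 12. Longest linear sequence: 10 (steps 1 to 9 and step 12); steps 10 and 11 form the short branch to 20.

Step 8 (key step). What may go wrong:
- protonation of the aryl anion 13 before the acyl shift, which gives O-arylation in place of insertion;
- partial addition of acetate at C5 if the polarization by the C4 ether is weaker than expected on this crowded aryne;
- capture of the product phenoxide by a second aryne;
- attack of fluoride at sulfur in place of silicon.

Fallback for step 8, setting out from 6 and returning at 15: the acetyl group is introduced by directed lithiation and no aryne is used. Reduction of 6 with LiAlH4 should give (2R)-4-(methoxymethoxy)-2-(6-methylhepta-1,5-dien-2-yl)-2,3-dihydro-1-benzofuran-6-ol F1. Acetalization with chloromethyl methyl ether and K2CO3 should give (2R)-4,6-bis(methoxymethoxy)-2-(6-methylhepta-1,5-dien-2-yl)-2,3-dihydro-1-benzofuran F2. Lithiation with n-BuLi in THF at 0 °C at the carbon between the two acetal groups, then acylation with N-methoxy-N-methylacetamide, should give 1-[(2R)-4,6-bis(methoxymethoxy)-2-(6-methylhepta-1,5-dien-2-yl)-2,3-dihydro-1-benzofuran-5-yl]ethanone F3. Mild acid methanolysis as in step 9 then gives 15.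

Step 3. What may go wrong:
- poor facial selectivity in the C–O bond-forming attack on the π-allyl intermediate;
- carbopalladation of the 1,1-disubstituted double bond of 4, leading to a ring with a fully substituted C2;
- β-hydride elimination to open-chain dienes;
- loss of enantiomeric purity through re-ionization of the allylic aryl ether by zerovalent palladium.

Fallback for step 3, setting out from 3 and returning at 5: the annulation is run without a chiral ligand (Pd(OAc)2, Na2CO3, Bu4NCl, DMF, 80 °C) to give rac-4-hydroxy-2-(6-methylhepta-1,5-dien-2-yl)-2,3-dihydro-1-benzofuran-6-yl N,N-diethylcarbamate F4. The enantiomers are separated by preparative chromatography on a chiral stationary phase. The (2S)-4-hydroxy-2-(6-methylhepta-1,5-dien-2-yl)-2,3-dihydro-1-benzofuran-6-yl N,N-diethylcarbamate F5 is set aside and the 2R enantiomer is 5. The source of stereocontrol thus changes from catalysis to resolution, at an early stage where material is cheap.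

Step 5. What may go wrong:
- competing deprotonation at C7, between the carbamate and the ring oxygen;
- migration of the carbamoyl group to carbon (anionic ortho-Fries) if the temperature rises before silylation;
- deprotonation at the allylic C2 or benzylic C3 with opening of ring B.

Fallback for step 5, setting out from 5 and returning at 8: the position is fixed by the free C4 hydroxyl group and not by kinetic deprotonation. Amine-catalysed ortho-bromination of 5 (N-bromosuccinimide, catalytic iPr2NH, CH2Cl2, −78 to 0 °C) should give (2R)-5-bromo-4-hydroxy-2-(6-methylhepta-1,5-dien-2-yl)-2,3-dihydro-1-benzofuran-6-yl N,N-diethylcarbamate F6, because C5 is the only free position ortho to that hydroxyl group. Acetalization as in step 4 gives (2R)-5-bromo-4-(methoxymethoxy)-2-(6-methylhepta-1,5-dien-2-yl)-2,3-dihydro-1-benzofuran-6-yl N,N-diethylcarbamate F7. Bromine–lithium exchange with n-BuLi at −78 °C generates 7 at a defined carbon, and Me3SiCl gives 8.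

Step 2. What may go wrong:
- iodination at a carbon next to the carbamate in place of the carbon between the hydroxyl groups;
- a second iodination.

Fallback for step 2, setting out from 1 and returning at 5: the order of events is reversed, so that iodination has only one possible site. 1 is iodinated (I2, NaHCO3, THF–H2O, 0 °C) to 2-iodobenzene-1,3,5-triol F8, which is used at once. Annulation with 4 under the conditions of step 3 gives (2R)-2-(6-methylhepta-1,5-dien-2-yl)-2,3-dihydro-1-benzofuran-4,6-diol F9. One equivalent of N,N-diethylcarbamoyl chloride with K2CO3 then acylates the less hindered C6 hydroxyl group to give 5. The price is a site-selective acylation of a diol.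

Step 12. What may go wrong:
- addition of a second molecule of 20 to the methide 22, giving a methylene-bis-pyranone;
- aminomethylation of 15 by unconsumed iminium salt;
- reversible O-alkylation that slows the productive C-alkylation.

Fallback for step 12, setting out from 15 and returning at 23: the roles of the two partners are exchanged. 15 is aminomethylated at C7 with dimethylmethyleneammonium iodide to 1-[(2R)-7-[(dimethylamino)methyl]-4,6-dihydroxy-2-(6-methylhepta-1,5-dien-2-yl)-2,3-dihydro-1-benzofuran-5-yl]ethanone F10, which is isolated. Heating F10 with 20 in MeCN expels dimethylamine to give the ortho-quinone methide of ring A, which is trapped by the enolic C3 of 20 to give 23. No pyranone methide is present, so the bis-pyranone cannot form.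

## Further compounds

F1 | step 8 | (2R)-4-(methoxymethoxy)-2-(6-methylhepta-1,5-dien-2-yl)-2,3-dihydro-1-benzofuran-6-ol | C=C(CCC=C(C)C)[C@H]1Cc2c(OCOC)cc(O)cc2O1
F2 | step 8 | (2R)-4,6-bis(methoxymethoxy)-2-(6-methylhepta-1,5-dien-2-yl)-2,3-dihydro-1-benzofuran | C=C(CCC=C(C)C)[C@H]1Cc2c(OCOC)cc(OCOC)cc2O1
F3 | step 8 | 1-[(2R)-4,6-bis(methoxymethoxy)-2-(6-methylhepta-1,5-dien-2-yl)-2,3-dihydro-1-benzofuran-5-yl]ethanone | C=C(CCC=C(C)C)[C@H]1Cc2c(OCOC)c(C(C)=O)c(OCOC)cc2O1
F4 | step 3 | rac-4-hydroxy-2-(6-methylhepta-1,5-dien-2-yl)-2,3-dihydro-1-benzofuran-6-yl N,N-diethylcarbamate | C=C(CCC=C(C)C)C1Cc2c(O)cc(OC(=O)N(CC)CC)cc2O1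
F5 | step 3 | (2S)-4-hydroxy-2-(6-methylhepta-1,5-dien-2-yl)-2,3-dihydro-1-benzofuran-6-yl N,N-diethylcarbamate | C=C(CCC=C(C)C)[C@@H]1Cc2c(O)cc(OC(=O)N(CC)CC)cc2O1
F6 | step 5 | (2R)-5-bromo-4-hydroxy-2-(6-methylhepta-1,5-dien-2-yl)-2,3-dihydro-1-benzofuran-6-yl N,N-diethylcarbamate | C=C(CCC=C(C)C)[C@H]1Cc2c(O)c(Br)c(OC(=O)N(CC)CC)cc2O1
F7 | step 5 | (2R)-5-bromo-4-(methoxymethoxy)-2-(6-methylhepta-1,5-dien-2-yl)-2,3-dihydro-1-benzofuran-6-yl N,N-diethylcarbamate | C=C(CCC=C(C)C)[C@H]1Cc2c(OCOC)c(Br)c(OC(=O)N(CC)CC)cc2O1
F8 | step 2 | 2-iodobenzene-1,3,5-triol | Oc1cc(O)c(I)c(O)c1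
F9 | step 2 | (2R)-2-(6-methylhepta-1,5-dien-2-yl)-2,3-dihydro-1-benzofuran-4,6-diol | C=C(CCC=C(C)C)[C@H]1Cc2c(O)cc(O)cc2O1
F10 | step 12 | 1-[(2R)-7-[(dimethylamino)methyl]-4,6-dihydroxy-2-(6-methylhepta-1,5-dien-2-yl)-2,3-dihydro-1-benzofuran-5-yl]ethanone | C=C(CCC=C(C)C)[C@H]1Cc2c(O)c(C(C)=O)c(O)c(CN(C)C)c2O1
A1 | alternative 1 | 1-[(2R)-7-{[6-ethyl-4-(methoxymethoxy)-5-methyl-2-oxopyran-3-yl]methyl}-4,6-bis(methoxymethoxy)-2-[6-methyl-2-(triethylsilyloxy)-1-(trimethylsilyl)hept-5-en-2-yl]-2,3-dihydro-1-benzofuran-5-yl]ethanone | C[Si](C)(C)CC(O[Si](CC)(CC)CC)(CCC=C(C)C)[C@H]1Cc2c(OCOC)c(C(C)=O)c(OCOC)c(Cc3c(OCOC)c(C)c(CC)oc3=O)c2O1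
A2 | alternative 1 | 1-[3-{[6-ethyl-4-(methoxymethoxy)-5-methyl-2-oxo-2H-pyran-3-yl]methyl}-4-iodo-2,6-bis(methoxymethoxy)phenyl]ethanone | CC(=O)c1c(OCOC)cc(I)c(Cc2c(OCOC)c(C)c(CC)oc2=O)c1OCOC
A3 | alternative 1 | (2R)-2-[6-methyl-2-(triethylsilyloxy)-1-(trimethylsilyl)hept-5-en-2-yl]oxirane | C[Si](C)(C)CC(O[Si](CC)(CC)CC)(CCC=C(C)C)[C@H]1CO1
A4 | alternative 1 | norbornene (bicyclo[2.2.1]hept-2-ene) | C1=CC2CCC1C2
A5 | alternative 2 | (4R,5R)-4,5-dicyclohexyl-2-[(2R)-7-methyl-3-methylidene-1-(2,4,6-trifluorophenyl)oct-6-en-2-yl]-1,3,2-dioxaborolane | C=C(CCC=C(C)C)[C@@H](Cc1c(F)cc(F)cc1F)B1O[C@H](C2CCCCC2)[C@@H](C2CCCCC2)O1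
A6 | alternative 2 | (4R,5R)-4,5-dicyclohexyl-2-[(2,4,6-trifluorophenyl)methyl]-1,3,2-dioxaborolane | Fc1cc(F)c(CB2O[C@H](C3CCCCC3)[C@@H](C3CCCCC3)O2)c(F)c1
A7 | alternative 2 | (dichloromethyl)lithium | [Li]C(Cl)Cl
A8 | alternative 2 | (6-methylhepta-1,5-dien-2-yl)magnesium bromide | C=C([Mg]Br)CCC=C(C)C
A9 | alternative 3 | 1-[(2R)-7-[(6-ethyl-4-hydroxy-5-methyl-2-oxopyran-3-yl)methyl]-4,6-bis(methoxymethoxy)-2-(6-methylhepta-1,5-dien-2-yl)-2,3-dihydro-1-benzofuran-5-yl]ethanone | C=C(CCC=C(C)C)[C@H]1Cc2c(OCOC)c(C(C)=O)c(OCOC)c(Cc3c(O)c(C)c(CC)oc3=O)c2O1
A10 | alternative 3 | methyl (2Z)-3-({3-[(2R)-5-acetyl-4,6-bis(methoxymethoxy)-2-(6-methylhepta-1,5-dien-2-yl)-2,3-dihydro-1-benzofuran-7-yl]propanoyl}oxy)-2-methylpent-2-enoate | C=C(CCC=C(C)C)[C@H]1Cc2c(OCOC)c(C(C)=O)c(OCOC)c(CCC(=O)O/C(CC)=C(/C)C(=O)OC)c2O1
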